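**Assumption (one line):** The SMILES gives (2S) at C2. The (S,S)-Box ligand is assumed to deliver that enantiomer (the ligand enantiomer would be matched empirically). Resorcinol + prenal is assumed to give the 7-hydroxychromene as the major regioisomer.

## Retrosynthetic overview
1. The target comes from its tri-MOM ether by global deprotection.
2. The chromanone ring (C3–C4 and C2–O1 bonds) is formed last, in one radical annulation: an aroyl radical from a 2-hydroxyaryl aldehyde (A ring) adds to a 6-vinylchromene (B ring). A chiral Cu(II)-phenoxide then captures the benzylic radical and sets C2.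
3. The A-ring aldehyde comes from resorcinol: bis-MOM protection, C2-prenylation, C–H borylation/oxidation (the third, meta oxygen), then ortho-formylation.
4. The B-ring styrene comes from resorcinol + prenal (2,2-dimethylchromene), ortho-formylation, MOM protection and methylenation.
5. Ring order: the B-ring pyran is made first, the A-ring is fully functionalised next, and the pyranone C ring is closed last.

## Route

**Step 1**
Reactants: **1** resorcinol
Product: **2** 1,3-bis(methoxymethoxy)benzene
Conditions: NaH, MOMCl, THF, 0 °C → rt
Reagents that add atoms: chloromethyl methyl ether, ClCOC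
Why: Williamson-type O-alkylation gives the bis-MOM ether, which is the directing group for the next lithiation and the A-ring protection.

**Step 2**
Reactants: **2**; **3** prenyl bromide (1-bromo-3-methylbut-2-ene, CC(C)=CCBr)
Product: **4** 2-prenyl-1,3-bis(methoxymethoxy)benzene
Conditions: n-BuLi, THF, 0 °C; then CuBr·SMe2 (10 mol %), **3**, −78 °C → rt
Reagents that add atoms: none
Why: Directed ortho-metalation occurs at C2 between the two OMOM groups, and Cu catalysis makes the allylation SN2-selective, so the normal prenyl unit is kept rather than the reverse-prenyl isomer.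

**Step 3**
Reactants: **4**
Product: **5** 3,5-bis(methoxymethoxy)-4-(3-methylbut-2-en-1-yl)phenol
Conditions: (i) [Ir(OMe)(cod)]2 (1.5 mol %), dtbpy (3 mol %), B2pin2, THF, 80 °C; (ii) 30% H2O2, 3 M NaOH, 0 °C (one pot)
Reagents that add atoms: hydrogen peroxide, OO (supplies the new phenolic O)
Why: Ir-catalysed C–H borylation is sterically controlled and goes only to C5, the position meta to both OMOM groups (C2 is blocked by prenyl). Oxidation of the C–B bond then installs the third oxygen, and the hindered trisubstituted prenyl alkene and the MOM groups survive.

**Step 4**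
Reactants: **5**
Product: **6** 6-hydroxy-2,4-bis(methoxymethoxy)-3-(3-methylbut-2-en-1-yl)benzaldehyde
Conditions: MgCl2, Et3N, (CH2O)n, MeCN, reflux
Reagents that add atoms: paraformaldehyde, C=O
Why: Mg-phenoxide-directed ortho-formylation (Casnati–Skattebøl) occurs next to the only free OH. The two ortho positions are equivalent, so there is no regiochemical ambiguity, and the free OH becomes the future ring O1 (so prenyl ends up at C6).

**Step 5**
Reactants: **1** resorcinol; **7** prenal (3-methylbut-2-enal, CC(C)=CC=O)
Product: **8** 7-hydroxy-2,2-dimethyl-2H-chromene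
Conditions: pyridine, 120 °C
Reagents that add atoms: none
Why: Phenol–enal condensation followed by oxa-6π electrocyclisation of the o-quinone methide builds the 2,2-dimethylchromene. Reaction para to the other OH gives the linear 7-hydroxy isomer.

**Step 6**
Reactants: **8**
Product: **9** 7-hydroxy-2,2-dimethyl-2H-chromene-6-carbaldehyde
Conditions: MgCl2, Et3N, (CH2O)n, MeCN, reflux
Reagents that add atoms: paraformaldehyde, C=O
Why: Ortho-formylation of the Mg phenoxide goes to C6 (para to the pyran O), not to C8, which is flanked by two oxygens and hindered.

**Step 7**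
Reactants: **9**
Product: **10** 7-(methoxymethoxy)-2,2-dimethyl-2H-chromene-6-carbaldehyde
Conditions: MOMCl, iPr2NEt, CH2Cl2, 0 °C → rt
Reagents that add atoms: chloromethyl methyl ether, ClCOC
Why: Protecting the phenol prevents o-quinone-methide formation and Cu-phenoxide interference in the radical step.

**Step 8**
Reactants: **10**
Product: **11** 6-vinyl-7-(methoxymethoxy)-2,2-dimethyl-2H-chromene
Conditions: Ph3P⁺CH3 Br⁻, KOtBu, THF, 0 °C → rt
Reagents that add atoms: methyltriphenylphosphonium bromide, C[P+](c1ccccc1)(c1ccccc1)c1ccccc1.[Br-] (supplies the =CH2 carbon)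
Why: Wittig methylenation gives the unhindered styrene, which is the radical acceptor; the MOM ether and chromene are base-stable.

**Step 9 (key step)**
Reactants: **6** aldehyde; **11** styrene (2 equiv)
Product: **12** (2S)-5,7-bis(methoxymethoxy)-2-[7-(methoxymethoxy)-2,2-dimethyl-2H-chromen-6-yl]-6-(3-methylbut-2-en-1-yl)chroman-4-one
Conditions: [Cu(MeCN)4]PF6 (10 mol %), (S,S)-tBu-Box (12 mol %), tert-butyl perbenzoate (2 equiv), PhCF3, 60 °C
Reagents that add atoms: none
Why: Proposed new method: tBuO•, from Cu(I) + perester, abstracts the aldehyde H to give an aroyl radical. This adds anti-Markovnikov to the terminal CH2 of the styrene (forming the C3–C4 bond) to give a benzylic radical. The free A-ring phenol, bound as a chiral Cu(II)-phenoxide, traps that radical, and C–O reductive elimination from Cu(III) closes the six-membered ring (C2–O1) and sets C2 as (S). The closest known chemistry is radical acylation of styrenes with aldehydes combined with Cu/Box enantioselective radical C–O coupling (Kharasch–Sosnovsky type); the hindered prenyl and chromene alkenes are much poorer acceptors for a nucleophilic acyl radical than the terminal styrene.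

**Step 10**
Reactants: **12**
Product: **13** (2S)-5,7-dihydroxy-2-(7-hydroxy-2,2-dimethyl-2H-chromen-6-yl)-6-(3-methylbut-2-en-1-yl)chroman-4-one
Conditions: 3 M HCl, MeOH/THF (1:1), 25–40 °C
Reagents that add atoms: none
Why: Acid-catalysed MOM acetal cleavage (transacetalisation to CH2(OMe)2) is mild enough to spare the chromene, the prenyl group and the C2 stereocentre (the flavanone ring is stable to acid and is not epimerised).

## Compound list
1 | resorcinol | Oc1cccc(O)c1 | starting material
2 | 1,3-bis(methoxymethoxy)benzene | COCOc1cccc(OCOC)c1 | intermediate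
3 | prenyl bromide | CC(C)=CCBr | starting material
4 | 2-prenyl-1,3-bis(methoxymethoxy)benzene | CC(C)=CCc1c(OCOC)cccc1OCOC | intermediate
5 | 3,5-bis(methoxymethoxy)-4-prenylphenol | CC(C)=CCc1c(OCOC)cc(O)cc1OCOC | intermediate
6 | 6-hydroxy-2,4-bis(methoxymethoxy)-3-prenylbenzaldehyde | O=Cc1c(O)cc(OCOC)c(CC=C(C)C)c1OCOC | intermediate
7 | prenal | CC(C)=CC=O | starting material
8 | 7-hydroxy-2,2-dimethyl-2H-chromene | CC1(C)C=Cc2ccc(O)cc2O1 | intermediate
9 | 7-hydroxy-2,2-dimethyl-2H-chromene-6-carbaldehyde | CC1(C)C=Cc2cc(C=O)c(O)cc2O1 | intermediate
10 | 7-(methoxymethoxy)-2,2-dimethyl-2H-chromene-6-carbaldehyde | CC1(C)C=Cc2cc(C=O)c(OCOC)cc2O1 | intermediate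
11 | 6-vinyl-7-(methoxymethoxy)-2,2-dimethyl-2H-chromene | CC1(C)C=Cc2cc(C=C)c(OCOC)cc2O1 | intermediate
12 | tri-MOM derivative of the target | CC(C)=CCc1c(OCOC)cc2c(c1OCOC)C(=O)C[C@@H](c1cc3c(cc1OCOC)OC(C)(C)C=C3)O2 | intermediate
13 | (2S)-5,7-dihydroxy-2-(7-hydroxy-2,2-dimethyl-2H-chromen-6-yl)-6-(3-methylbut-2-en-1-yl)chroman-4-one | CC(C)=CCc1c(O)cc2c(c1O)C(=O)C[C@@H](c1cc3c(cc1O)OC(C)(C)C=C3)O2 | target

## Totals
Total steps: 10. Longest linear sequence: 6 (1 → 2 → 4 → 5 → 6 → 12 → 13, and equally 1 → 8 → 9 → 10 → 11 → 12 → 13).

## Three steps most likely to fail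
1. **Step 9 (radical annulation).** Risks are aroyl-radical over-oxidation and a racemic background from the strongly stabilised p-alkoxybenzylic cation. Fallback: run an oxidative radical acylation of the styrene without the chiral Cu, giving the 2'-hydroxychalcone. Then close the ring by an enantioselective organocatalytic oxa-Michael cyclisation (chiral bifunctional iminophosphorane or thiourea), so C2 is set by polar catalysis instead.
2. **Step 3 (Ir borylation/oxidation on the prenylated substrate).** The prenyl alkene may isomerise or hydroborate. Fallback: borylate and oxidise 1,3-bis(MOMO)benzene first, giving 3,5-bis(MOMO)phenol. Then silylate the phenol (TBS), lithiate C4 between the two OMOM groups and prenylate (Cu-catalysed), and remove the silyl group, so the prenyl group is added after the borylation.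
3. **Step 10 (global deprotection).** The acid-labile chromene and prenyl phenol could cyclise or ring-open, or the flavanone could racemise. Fallback: use SEM instead of MOM in Steps 1 and 7, then remove all three SEM ethers under acid-free conditions (TBAF/ethylenediamine in DMF, or MgBr2·OEt2).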